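**Plan**
- Retrosynthesis: once the protecting groups are removed (ring A acetate and methyl ester, ring B methoxymethyl ether and benzylic silyl ether), the only skeletal cut runs through ring A, at C4–C5 and C1–C6.
- Enabling feature: in ring A the carboxyl carbon C1 lies between the C2 hydroxyl and the C6 aryloxy oxygen, C3 carries the prenyl group and C4/C5 are adjacent CH units. C1–C4 therefore map onto C3–C6 of a 3-carbomethoxy-4-acyloxy-5-prenyl-2-pyrone, and C5/C6 onto the two carbons of a terminal aryl ethynyl ether.
- Pyrone branch (steps 1–4): 5-methylhex-4-enoic acid is joined to dimethyl malonate, the tricarbonyl is formylated through its dianion and lactonised, and the 4-hydroxyl is acetylated.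
- Ring B branch (steps 5–11): creosol is ortho-formylated, O-demethylated, mono-protected, converted into the dichlorovinyl ether with trichloroethylene, reduced, silylated and turned into the ethynyl ether. Ring B is carried through intact.
- Ring A is the only ring made and arises last, by [4+2] addition and loss of CO2 (step 12). Ester dealkylation, deacetylation and mild acid finish the route (steps 13–14).
- Stereochemistry: the target has no stereocentre and no stereogenic double bond, so nothing has to be set.

Key step: step 12

Remark on the chemistry: the acyl malonate 4 is a strong carbon acid that would be alkylated or merely deprotonated by amide acetals, so the future C6 of the pyrone is introduced by formylating its dianion. The benzylic alcohol of ring B is carried as a silyl ether so that it is released under milder acid than an alkyl methoxymethyl ether would need.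

**Route**

Step 1
Reactants: 1 5-methylhex-4-enoic acid
Product: 2 5-methylhex-4-enoyl chloride
Conditions: (COCl)2, DMF (cat.), CH2Cl2, 0 °C to rt; concentrated and used crude
Reagents that add atoms: oxalyl chloride, ClC(=O)C(Cl)=O
Why: Acid chloride formation through the chloroiminium species made from DMF is mild and fast, and the trisubstituted alkene should survive the short exposure to HCl in a non-polar solvent.

Step 2
Reactants: 2 5-methylhex-4-enoyl chloride; 3 dimethyl malonate
Product: 4 dimethyl 2-(5-methylhex-4-enoyl)propanedioate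
Conditions: MgCl2 (1 equiv), Et3N (2 equiv), MeCN, 0 °C to rt; 1 M HCl work-up
Reagents that add atoms: none
Why: Soft-enolisation C-acylation of a malonate (the MgCl2-chelated enolate attacks the acid chloride) should stop at the monoacyl stage because the product is held as an unreactive chelate.

Step 3
Reactants: 4 dimethyl 2-(5-methylhex-4-enoyl)propanedioate
Product: 6 methyl 4-hydroxy-5-(3-methylbut-2-enyl)-2-oxo-2H-pyran-3-carboxylate, via formyl tricarbonyl 5 (not isolated)
Conditions: LiN(iPr)2 (2.5 equiv), THF, −78 to −20 °C; HCO2Et (3 equiv), −78 °C to rt; 1 M HCl; then PhMe, 80 °C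
Reagents that add atoms: ethyl formate, CCOC=O
Why: The acidic methine and then the ketone α′-methylene are deprotonated, the dianion undergoes a crossed Claisen formylation at its more basic carbon, and after acidification the hydroxymethylene oxygen of the resulting 1,3,5-tricarbonyl attacks one malonate ester and expels methanol, the usual lactonisation of such tricarbonyls to 4-hydroxy-2-pyrones.

Step 4
Reactants: 6 methyl 4-hydroxy-5-(3-methylbut-2-enyl)-2-oxo-2H-pyran-3-carboxylate
Product: 7 methyl 4-acetoxy-5-(3-methylbut-2-enyl)-2-oxo-2H-pyran-3-carboxylate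
Conditions: Ac2O, pyridine, CH2Cl2, 0 °C to rt; evaporated under anhydrous conditions and used fresh
Reagents that add atoms: acetic anhydride, CC(=O)OC(C)=O
Why: O-acetylation of the vinylogous acid at the 4-oxygen (enol ester formation) turns a strong donor into a weak one and removes the acidic proton that would otherwise add to the ynol ether.

Step 5
Reactants: 8 creosol (2-methoxy-4-methylphenol)
Product: 9 2-hydroxy-3-methoxy-5-methylbenzaldehyde
Conditions: (CH2O)n, MgCl2, Et3N, MeCN, reflux; 1 M HCl work-up
Reagents that add atoms: paraformaldehyde (formaldehyde), C=O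
Why: MgCl2-mediated ortho-formylation of a phenol with paraformaldehyde (Casnati–Skattebøl reaction) can only reach C6, because the other ortho position carries the methoxy group and the para position the methyl group.

Step 6
Reactants: 9 2-hydroxy-3-methoxy-5-methylbenzaldehyde
Product: 10 2,3-dihydroxy-5-methylbenzaldehyde
Conditions: BBr3, CH2Cl2, −78 °C to rt; H2O
Reagents that add atoms: none
Why: Lewis-acid cleavage of the aryl methyl ether by BBr3 is standard for ortho-vanillin-type aldehydes, and the aldehyde is recovered from its boron complex on hydrolysis.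

Step 7
Reactants: 10 2,3-dihydroxy-5-methylbenzaldehyde
Product: 11 2-hydroxy-3-(methoxymethoxy)-5-methylbenzaldehyde
Conditions: NaH (2.2 equiv), DMSO–THF, 0 °C to rt; MOMCl (1.0 equiv)
Reagents that add atoms: chloromethyl methyl ether, COCCl
Why: Williamson alkylation of the dianion should occur at the more basic, non-conjugated 3-phenoxide, because the 2-phenoxide is delocalised into the formyl group and chelated, which is the known selectivity of 2,3-dihydroxybenzaldehyde dianions.

Step 8
Reactants: 11 2-hydroxy-3-(methoxymethoxy)-5-methylbenzaldehyde; 12 trichloroethylene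
Product: 13 2-[(E)-1,2-dichloroethenoxy]-3-(methoxymethoxy)-5-methylbenzaldehyde
Conditions: K2CO3, DMF, 70 °C
Reagents that add atoms: none
Why: Base converts trichloroethylene into dichloroacetylene, to which the phenoxide adds in anti fashion to give the (E)-dichlorovinyl ether (vinylic substitution by elimination–addition), the usual first stage of the dichlorovinyl ether route to ynol ethers.

Step 9
Reactants: 13 2-[(E)-1,2-dichloroethenoxy]-3-(methoxymethoxy)-5-methylbenzaldehyde
Product: 14 [2-[(E)-1,2-dichloroethenoxy]-3-(methoxymethoxy)-5-methylphenyl]methanol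
Conditions: NaBH4, MeOH–THF, 0 °C
Reagents that add atoms: none
Why: Hydride reduction of the aldehyde is chemoselective, since vinyl chlorides and acetals are inert to NaBH4.

Step 10
Reactants: 14 [2-[(E)-1,2-dichloroethenoxy]-3-(methoxymethoxy)-5-methylphenyl]methanol
Product: 15 tert-butyl[[2-[(E)-1,2-dichloroethenoxy]-3-(methoxymethoxy)-5-methylphenyl]methoxy]dimethylsilane
Conditions: TBSCl, imidazole, DMF, rt
Reagents that add atoms: tert-butyldimethylsilyl chloride, CC(C)(C)[Si](C)(C)Cl
Why: Imidazole-promoted silylation of the primary alcohol gives an ether that tolerates butyllithium and later keeps the hydroxyl from adding across the ynol ether.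

Step 11
Reactants: 15 tert-butyl[[2-[(E)-1,2-dichloroethenoxy]-3-(methoxymethoxy)-5-methylphenyl]methoxy]dimethylsilane
Product: 18 tert-butyl[[2-(ethynyloxy)-3-(methoxymethoxy)-5-methylphenyl]methoxy]dimethylsilane, via chloroethynyl ether 16 (not isolated), via lithium acetylide 17 (not isolated)
Conditions: n-BuLi (2.3 equiv), THF, −78 to −40 °C; H2O, −78 °C; cold basic work-up, used promptly
Reagents that add atoms: none
Why: Vinylic deprotonation and loss of LiCl give the chloroalkyne, chlorine–lithium exchange gives the acetylide and protonation the terminal ynol ether (dichlorovinyl ether route to ynol ethers), all of which should be much faster at −78 °C than lithiation next to the methoxymethyl ether.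

Step 12
Reactants: 7 methyl 4-acetoxy-5-(3-methylbut-2-enyl)-2-oxo-2H-pyran-3-carboxylate; 18 tert-butyl[[2-(ethynyloxy)-3-(methoxymethoxy)-5-methylphenyl]methoxy]dimethylsilane
Product: 20 methyl 2-acetoxy-6-[2-[(tert-butyldimethylsilyl)oxymethyl]-6-(methoxymethoxy)-4-methylphenoxy]-3-(3-methylbut-2-enyl)benzoate, via bridged lactone 19 (not isolated)
Conditions: 7 (1.3 equiv), 2,6-di-tert-butyl-4-methylpyridine (0.1 equiv), PhMe (0.5 M), 100–110 °C, sealed tube, Ar
Reagents that add atoms: none
Why: The diene C3–C6 of pyrone 7, made electron-poor by the lactone carbonyl and the C3 ester and with its 4-oxygen muted as an acetate, should combine with the electron-rich triple bond of 18 in a concerted but asynchronous [4+2] cycloaddition of inverse electron demand, the bond from the terminal alkyne carbon to pyrone C6 forming ahead of the bond from the oxygen-bearing alkyne carbon to C3. The closest known reactions are the cycloadditions of 3-carbomethoxy-2-pyrones with ketene acetals, ynamines and alkoxyalkynes, which give ortho-oxygenated benzoates after decarboxylation. Ring A closes in two stages: the intermolecular [4+2] addition gives the 2-oxabicyclo[2.2.2]octa-5,7-dien-3-one 19, and a retro-[4+2] extrusion of CO2 leaves the six-membered carbocycle already aromatic, so no oxidation is needed. No stereocentre survives, because the two bridgehead centres of 19 become sp2 when CO2 departs. The step needs regioselectivity (aryloxy next to the ester), and this should follow from matched polarisation: pyrone C6 is the vinylogous acceptor terminus of both carbonyl groups and the unsubstituted alkyne carbon is the nucleophilic terminus of the ynol ether. The prenyl alkene should not compete because it is neither electron-rich nor strained, and the acetate and the hindered pyridine keep acidic species away from the ynol ether.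

Step 13
Reactants: 20 methyl 2-acetoxy-6-[2-[(tert-butyldimethylsilyl)oxymethyl]-6-(methoxymethoxy)-4-methylphenoxy]-3-(3-methylbut-2-enyl)benzoate
Product: 22 6-[2-[(tert-butyldimethylsilyl)oxymethyl]-6-(methoxymethoxy)-4-methylphenoxy]-2-hydroxy-3-(3-methylbut-2-enyl)benzoic acid, via lithium acetoxybenzoate 21 (not isolated)
Conditions: LiI (8 equiv), pyridine, 115 °C; then LiOH (2 M aq.), MeOH, rt; cold dilute HCl to pH 3–4
Reagents that add atoms: none
Why: Iodide attacks the ester methyl group in an SN2 dealkylation that is indifferent to the two ortho substituents blocking acyl attack, and it is run while the phenol is still acetylated so that the leaving carboxylate is not deactivated by an ortho phenoxide; hydroxide then cleaves the aryl acetate at room temperature (saponification).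

Step 14
Reactants: 22 6-[2-[(tert-butyldimethylsilyl)oxymethyl]-6-(methoxymethoxy)-4-methylphenoxy]-2-hydroxy-3-(3-methylbut-2-enyl)benzoic acid
Product: 23 2-hydroxy-6-[2-hydroxy-6-(hydroxymethyl)-4-methylphenoxy]-3-(3-methylbut-2-enyl)benzoic acid (CNP0140656.0)
Conditions: 2 M HCl (aq.), MeOH–THF, rt to 35 °C
Reagents that add atoms: none
Why: Dilute acid in methanol should solvolyse the primary silyl ether and the phenolic methoxymethyl acetal (acetal exchange) under conditions commonly tolerated by ortho-prenylphenols, while the doubly ortho-substituted carboxyl group does not esterify.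

**Compound list**
1 | 5-methylhex-4-enoic acid | CC(C)=CCCC(=O)O | starting material
2 | 5-methylhex-4-enoyl chloride | CC(C)=CCCC(=O)Cl | intermediate
3 | dimethyl malonate | COC(=O)CC(=O)OC | starting material
4 | dimethyl 2-(5-methylhex-4-enoyl)propanedioate | COC(=O)C(C(=O)OC)C(=O)CCC=C(C)C | intermediate
5 | dimethyl 2-(2-formyl-5-methylhex-4-enoyl)propanedioate (drawn as the aldehyde tautomer; racemic and enolised) | COC(=O)C(C(=O)OC)C(=O)C(C=O)CC=C(C)C | intermediate (not isolated)
6 | methyl 4-hydroxy-5-(3-methylbut-2-enyl)-2-oxo-2H-pyran-3-carboxylate | COC(=O)C1=C(O)C(CC=C(C)C)=COC1=O | intermediate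
7 | methyl 4-acetoxy-5-(3-methylbut-2-enyl)-2-oxo-2H-pyran-3-carboxylate | COC(=O)C1=C(OC(C)=O)C(CC=C(C)C)=COC1=O | intermediate
8 | creosol (2-methoxy-4-methylphenol) | COc1cc(C)ccc1O | starting material
9 | 2-hydroxy-3-methoxy-5-methylbenzaldehyde | COc1cc(C)cc(C=O)c1O | intermediate
10 | 2,3-dihydroxy-5-methylbenzaldehyde | Cc1cc(O)c(O)c(C=O)c1 | intermediate
11 | 2-hydroxy-3-(methoxymethoxy)-5-methylbenzaldehyde | COCOc1cc(C)cc(C=O)c1O | intermediate
12 | trichloroethylene | ClC=C(Cl)Cl | starting material
13 | 2-[(E)-1,2-dichloroethenoxy]-3-(methoxymethoxy)-5-methylbenzaldehyde | COCOc1cc(C)cc(C=O)c1O/C(Cl)=C\Cl | intermediate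
14 | [2-[(E)-1,2-dichloroethenoxy]-3-(methoxymethoxy)-5-methylphenyl]methanol | COCOc1cc(C)cc(CO)c1O/C(Cl)=C\Cl | intermediate
15 | tert-butyl[[2-[(E)-1,2-dichloroethenoxy]-3-(methoxymethoxy)-5-methylphenyl]methoxy]dimethylsilane | COCOc1cc(C)cc(CO[Si](C)(C)C(C)(C)C)c1O/C(Cl)=C\Cl | intermediate
16 | tert-butyl[[2-(chloroethynyloxy)-3-(methoxymethoxy)-5-methylphenyl]methoxy]dimethylsilane | COCOc1cc(C)cc(CO[Si](C)(C)C(C)(C)C)c1OC#CCl | intermediate (not isolated)
17 | lithium acetylide of 18 | COCOc1cc(C)cc(CO[Si](C)(C)C(C)(C)C)c1OC#C[Li] | intermediate (not isolated)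
18 | tert-butyl[[2-(ethynyloxy)-3-(methoxymethoxy)-5-methylphenyl]methoxy]dimethylsilane | COCOc1cc(C)cc(CO[Si](C)(C)C(C)(C)C)c1OC#C | intermediate
19 | methyl 5-acetoxy-8-aryloxy-6-(3-methylbut-2-enyl)-3-oxo-2-oxabicyclo[2.2.2]octa-5,7-diene-4-carboxylate (aryl = ring B of 18; racemic) | COC(=O)C12C(=O)OC(C=C1Oc3c(OCOC)cc(C)cc3CO[Si](C)(C)C(C)(C)C)C(CC=C(C)C)=C2OC(C)=O | intermediate (not isolated)
20 | methyl 2-acetoxy-6-[2-[(tert-butyldimethylsilyl)oxymethyl]-6-(methoxymethoxy)-4-methylphenoxy]-3-(3-methylbut-2-enyl)benzoate | CC(C)=CCc1ccc(Oc2c(OCOC)cc(C)cc2CO[Si](C)(C)C(C)(C)C)c(C(=O)OC)c1OC(C)=O | intermediate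
21 | lithium 2-acetoxy-6-[2-[(tert-butyldimethylsilyl)oxymethyl]-6-(methoxymethoxy)-4-methylphenoxy]-3-(3-methylbut-2-enyl)benzoate | CC(C)=CCc1ccc(Oc2c(OCOC)cc(C)cc2CO[Si](C)(C)C(C)(C)C)c(C(=O)[O-])c1OC(C)=O.[Li+] | intermediate (not isolated)
22 | 6-[2-[(tert-butyldimethylsilyl)oxymethyl]-6-(methoxymethoxy)-4-methylphenoxy]-2-hydroxy-3-(3-methylbut-2-enyl)benzoic acid | CC(C)=CCc1ccc(Oc2c(OCOC)cc(C)cc2CO[Si](C)(C)C(C)(C)C)c(C(=O)O)c1O | intermediate
23 | 2-hydroxy-6-[2-hydroxy-6-(hydroxymethyl)-4-methylphenoxy]-3-(3-methylbut-2-enyl)benzoic acid | CC(C)=CCc1ccc(Oc2c(O)cc(C)cc2CO)c(C(=O)O)c1O | target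

**Totals**
Total step count: 14. Longest linear sequence: 10 steps (steps 5–14, from creosol).

**Steps most likely to fail**

1. Step 12. The terminal aryl ynol ether may oligomerise, or be consumed by acidic hydroxypyrone released when the enol acetate is transferred or displaced at pyrone C4, faster than the cycloaddition proceeds. The fallback sets out from 6 and exchanges the acyl group for an acetal that can neither be transferred nor leave as a carboxylate. Alkylation of 6 with MOMCl and iPr2NEt in CH2Cl2 at 0 °C should give methyl 4-(methoxymethoxy)-5-(3-methylbut-2-enyl)-2-oxo-2H-pyran-3-carboxylate F1. Heating F1 with 18 in o-xylene at 140 °C, a temperature the acetal and the ynol ether (which has no hydrogen for a retro-ene path) should bear, is expected to pass through the bridged lactone methyl 8-aryloxy-5-(methoxymethoxy)-6-(3-methylbut-2-enyl)-3-oxo-2-oxabicyclo[2.2.2]octa-5,7-diene-4-carboxylate F2, which loses CO2 in the flask, to methyl 6-[2-[(tert-butyldimethylsilyl)oxymethyl]-6-(methoxymethoxy)-4-methylphenoxy]-2-(methoxymethoxy)-3-(3-methylbut-2-enyl)benzoate F3. LiI in pyridine at 115 °C followed by mild acidification should give 6-[2-[(tert-butyldimethylsilyl)oxymethyl]-6-(methoxymethoxy)-4-methylphenoxy]-2-(methoxymethoxy)-3-(3-methylbut-2-enyl)benzoic acid F4. Treatment of F4 with 2 M HCl in MeOH–THF removes both acetals and the silyl ether and comes back to the route at 23.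

2. Step 3. The second deprotonation may be incomplete, or the tricarbonyl may be cleaved by alkoxide (retro-Claisen deacylation), so that the formyl carbon is not introduced cleanly. The fallback sets out from 1 and installs that carbon before the malonate is attached. Esterification of 1 (MeI, K2CO3, DMF) gives methyl 5-methylhex-4-enoate F5. Claisen formylation (NaH, HCO2Me, THF) gives methyl 2-formyl-5-methylhex-4-enoate F6, kept as its sodium enolate and O-methylated in the same flask (Me2SO4, K2CO3) to methyl (E)-2-(methoxymethylene)-5-methylhex-4-enoate F7. Saponification (LiOH, aqueous THF) gives (E)-2-(methoxymethylene)-5-methylhex-4-enoic acid F8. Oxalyl chloride converts it into (E)-2-(methoxymethylene)-5-methylhex-4-enoyl chloride F9, which acylates 3 under the MgCl2/Et3N conditions of step 2 to give dimethyl 2-[(E)-2-(methoxymethylene)-5-methylhex-4-enoyl]propanedioate F10. Dilute HCl in THF hydrolyses the vinylogous ester of F10 to the tricarbonyl 5, which lactonises as in step 3, so the route is rejoined at 6.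

3. Step 14. The free ring A phenol may cyclise onto the protonated prenyl double bond (chroman formation), or the benzylic alcohol may undergo solvolysis in methanol, while the phenolic acetal is still being cleaved. The fallback sets out from 20 and changes the order of events, so that the acid step is run while the ring A phenol is still blocked as its acetate and no methanol is present. Treatment of 20 with 2 M HCl in aqueous THF at 40 °C should give methyl 2-acetoxy-6-[2-hydroxy-6-(hydroxymethyl)-4-methylphenoxy]-3-(3-methylbut-2-enyl)benzoate F11. LiI in pyridine at 115 °C then gives lithium 2-acetoxy-6-[2-hydroxy-6-(hydroxymethyl)-4-methylphenoxy]-3-(3-methylbut-2-enyl)benzoate F12, which is not isolated. Aqueous LiOH at room temperature followed by careful acidification removes the acetate and comes back to the route at 23.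

**Further compounds**
F1 | step 12 | methyl 4-(methoxymethoxy)-5-(3-methylbut-2-enyl)-2-oxo-2H-pyran-3-carboxylate | COC(=O)C1=C(OCOC)C(CC=C(C)C)=COC1=O
F2 | step 12 | methyl 8-aryloxy-5-(methoxymethoxy)-6-(3-methylbut-2-enyl)-3-oxo-2-oxabicyclo[2.2.2]octa-5,7-diene-4-carboxylate (aryl = ring B of 18; racemic, not isolated) | COC(=O)C12C(=O)OC(C=C1Oc3c(OCOC)cc(C)cc3CO[Si](C)(C)C(C)(C)C)C(CC=C(C)C)=C2OCOC
F3 | step 12 | methyl 6-[2-[(tert-butyldimethylsilyl)oxymethyl]-6-(methoxymethoxy)-4-methylphenoxy]-2-(methoxymethoxy)-3-(3-methylbut-2-enyl)benzoate | CC(C)=CCc1ccc(Oc2c(OCOC)cc(C)cc2CO[Si](C)(C)C(C)(C)C)c(C(=O)OC)c1OCOC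
F4 | step 12 | 6-[2-[(tert-butyldimethylsilyl)oxymethyl]-6-(methoxymethoxy)-4-methylphenoxy]-2-(methoxymethoxy)-3-(3-methylbut-2-enyl)benzoic acid | CC(C)=CCc1ccc(Oc2c(OCOC)cc(C)cc2CO[Si](C)(C)C(C)(C)C)c(C(=O)O)c1OCOC
F5 | step 3 | methyl 5-methylhex-4-enoate | COC(=O)CCC=C(C)C
F6 | step 3 | methyl 2-formyl-5-methylhex-4-enoate (handled as its sodium enolate, not isolated) | COC(=O)C(C=O)CC=C(C)C
F7 | step 3 | methyl (E)-2-(methoxymethylene)-5-methylhex-4-enoate | CO/C=C(\CC=C(C)C)C(=O)OC
F8 | step 3 | (E)-2-(methoxymethylene)-5-methylhex-4-enoic acid | CO/C=C(\CC=C(C)C)C(=O)O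
F9 | step 3 | (E)-2-(methoxymethylene)-5-methylhex-4-enoyl chloride | CO/C=C(\CC=C(C)C)C(=O)Cl
F10 | step 3 | dimethyl 2-[(E)-2-(methoxymethylene)-5-methylhex-4-enoyl]propanedioate | CO/C=C(\CC=C(C)C)C(=O)C(C(=O)OC)C(=O)OC
F11 | step 14 | methyl 2-acetoxy-6-[2-hydroxy-6-(hydroxymethyl)-4-methylphenoxy]-3-(3-methylbut-2-enyl)benzoate | CC(C)=CCc1ccc(Oc2c(O)cc(C)cc2CO)c(C(=O)OC)c1OC(C)=O
F12 | step 14 | lithium 2-acetoxy-6-[2-hydroxy-6-(hydroxymethyl)-4-methylphenoxy]-3-(3-methylbut-2-enyl)benzoate (not isolated) | CC(C)=CCc1ccc(Oc2c(O)cc(C)cc2CO)c(C(=O)[O-])c1OC(C)=O.[Li+]
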